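The question was how much of the electrophile reacts in dawn and in noon, two flasks that differ in their nucleophile charge.

- dawn: electrophile 0.13 M; nucleophile 1.20 equiv; protic impurity 0.130 M; solid base 1.50 equiv; time 1.5 h
- noon: electrophile 0.13 M; nucleophile 1.80 equiv; protic impurity 0.130 M; solid base 1.50 equiv; time 1.5 h

    nucleophile + acid set free ⇌ protonated nucleophile, settled at all times (K1 = 610 M⁻¹)
    solid base ⇌ free base, rate k2*(cs2 - [free base]) while solid is left; crystals form when [free base] > cs2 (cs2 = 0.097 M, k2 = 2.9 × 10⁻⁴ s⁻¹)
    nucleophile + protic impurity → quenched reagent (k3 = 0.0044 M⁻¹ s⁻¹)
    electrophile + nucleophile → acid set free + product (k4 = 0.0011 M⁻¹ s⁻¹)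
    acid set free + free base ⇌ salt of the base, settled at all times (K5 = 9.0 M⁻¹)

* part of the electrophile that has reacted at the end, dawn
* part of the electrophile that has reacted at the end, noon
* what raising the equivalents of nucleophile from its lowest to its highest value here does to the part of the electrophile that has reacted (changes below 5 percentage points count as none) (it falls / no change / it rises)

- as a solid, counted per litre of solution: solid base
- at the start none of the solid base is in solution
- run time (dawn): 1.5 h

I kept a bill of nucleophile, in equivalents per electrophile charged. Each electrophile converted takes one nucleophile as reagent. While nucleophile lasts, it takes a second as protonated nucleophile, because at the start of dawn the acid set free meets a binding strength of 95 on nucleophile against 0.873 on saturated free base. The protic impurity competes for the same nucleophile with selectivity factor s = 4.00, so its surviving fraction is the surviving fraction of electrophile raised to the power s. At conversion x: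

bill = 2·x + ([protic impurity]/[electrophile], as charged)·(1 − (1 − x)^s)

At full conversion this gives the full bill, 3.00 equiv, the charge at which nucleophile stops being the limiting reagent. Dawn and noon both lie below it. The half-life of nucleophile against impurity as charged in dawn, 0.34 h, is shorter than the run, but it lengthens as the impurity is used, so I took the bill only as a ceiling on conversion at the end of the run in each flask.

Dawn, at a quarter: bill = 1.18 equiv, against 1.20 equiv charged, so the ceiling for dawn is near 25.8%.

Noon, at half: bill = 1.94 equiv, against 1.80 equiv charged, so the ceiling for noon lies below 50.0%.

The price of conversion is steepest at the start, at 6.00 equiv per whole electrophile. On the bill, noon's extra nucleophile therefore raises the ceiling by at least 10.0% of the electrophile, and I expected the answer to be it rises.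

The forecast gave 25% for dawn and 38% for noon, it rises: “the nucleophile runs out at roughly 25% conversion at 1.2 equiv”.

The simulation gave 24.0% in dawn and 37.7% in noon, so conversion it rises by 14 percentage points. Noon's answer moved by 5 points when its nucleophile alone went down to 1.58 equiv or up to 2.02 equiv, the size of change that would overturn these figures. Noon stood 1.20 equiv short of the full bill, and it still held 12.7% of its nucleophile free at the end.

The neighbour with 4.50 equiv of nucleophile lies above the full bill, which leaves 1.50 equiv, or 33.3% of its charge, even at full conversion. Computed, it reached 84.4% with 41% of its nucleophile free and 0.060% of its impurity left.

(The numbers of this flask belong to no real substance; the run is a simulation.)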